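**Numbering.** Target locants are used throughout: C1 (OMe), C2=C3 (C3 carries C7H2OBz), C4 (OH), C5 (OBz), C6 (OH). Shikimate C1, C2, C3, C4, C5, C6 and the carboxyl carbon correspond to target C3, C2, C1, C6, C5, C4 and C7. Compounds 1–18 are those of the steps below.

## The problem

The target is a single cyclohexene with no ring fusion. All seven carbons belong to a C7 cyclitol: C7 is a benzoyloxymethyl group on the alkene carbon C3, and C1, C4, C5 and C6 are contiguous oxygen-bearing stereocentres, (1S,4R,5R,6R). The oxygens on C1, C4 and C5 lie on one face and the C6 oxygen on the other. The trans C5/C6 pair can be taken from the chiral pool and used to steer C1 and C4. C1 and C4 sit at opposite ends of the C2=C3 bond, too far apart for one to induce the other directly. The four ring oxygens end in four different states (methyl ether, allylic alcohol, benzoate, alcohol), so C1 must be told from C4, and C5 from C4 within a cis-diol. The benzoates migrate to neighbouring free hydroxyls under base and do not survive hydride or alkoxide. The allylic C–O bonds at C1, C4 and C7 can ionise under strong acid or with zerovalent palladium, and every cyclohexadiene on the way can aromatise by losing water or a carboxylic acid. The enabling feature is that C1–O and C4–O are cis and flank C2=C3, which is the pattern left by a peroxide bridge across a C1=C2–C3=C4 diene. In addition, C5, C6 and C7 coincide with C5, C4 and the carboxyl carbon of (−)-shikimic acid.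

## Retrosynthesis

**18 ⇒ 17 + 10.** The C5–O acyl bond is cut last. A secondary benzoate between two free hydroxyls is the most migration-prone element, so no later step should follow its introduction. The forward reaction must pick the equatorial C5 hydroxyl of triol 17. The triol has the pseudoaxial/equatorial/equatorial pattern (C4/C5/C6) of a rhamno-type pyranoside triol, for which catalyst-directed acylation of the middle, equatorial oxygen of the cis pair is established.

**17 ⇒ 16 ⇒ 15 ⇒ 14.** The O–CH3 bond at C1 and two protecting groups are removed. Methylation needs C1–OH as the only free hydroxyl. In triol 14, C4/C5 is the only cis-vicinal pair and takes an acetonide (15), and C6 is already silylated. This is safer than trying to methylate C1 selectively beside C4, both being secondary allylic alcohols. One acid treatment of 16 then releases 17.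

**14 ⇒ 13.** The O–O bond is re-formed. Endoperoxide 13 holds the C1 and C4 oxygens on one face; the reduction touches no C–O bond.

**13 ⇒ 11 + 12.** The C1–O and C4–O bonds are cut together, which removes two stereocentres and one ring in a single move. Setting C1 and C4 in separate events (epoxide opening, allylic oxidation) would need two stereocontrolled steps. The forward reaction needs singlet oxygen to add to the face of diene 11 that is syn to C5–OH and anti to C6–OSi.

**11 ⇒ 9 + 10; 9 ⇒ 8.** C7 is taken back to the ester level. The ester must be reduced before the cycloaddition, because an ester-conjugated diene is a poor partner for electrophilic singlet oxygen. The same hydride step removes the C5 pivalate and exposes the directing hydroxyl. The primary alcohol is benzoylated first so that only one hydrogen-bond donor (C5–OH) remains.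

**8 ⇒ 7 ⇒ 6.** The diene is traced to a formal 1,4-elimination of the shikimate C3 oxygen and a C6 hydrogen. The easier 1,2-elimination of the shikimate C5 oxygen would give a cis-diol diene with the wrong C5/C6 relation. Because the dienes aromatise with acid or base, a neutral zerovalent-palladium elimination from cyclic carbonate 6 is chosen. It frees only the C6 hydroxyl in 7, so silylation to 8 is unambiguous.

**6 ⇒ 5 ⇒ 4 ⇒ 3 ⇒ 1.** The three shikimate hydroxyls are differentiated through the cis-3,4-acetonide 3. The lone hydroxyl is capped as a pivalate (4), the acetonide is exchanged for the carbonate (5, 6), and 1 supplies all seven carbons and both retained stereocentres.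

## Roads not taken

**Alternative 1:** The cut is at C1–O/C6–O (an oxirane) and at C3–C7. The cis-dihydrodiol A1 is protected as acetonide A2. Its unbrominated C1=C6 alkene is epoxidised with mCPBA on the face opposite the dioxolane to give A3. Methanolysis of A3 at the allylic C1 would then give the trans C1–OMe/C6–OH pair, and C7 would be added by palladium-catalysed coupling at the bromoalkene.
- Merits: both site and face selectivity of the epoxidation are well established for this diene class. The cis C4/C5 diol arrives protected, and the route is roughly five steps shorter.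
- Weak points: A1 comes from whole-cell arene oxidation, is not a bulk chemical and dehydrates easily. C7 must be attached late to a hindered, oxygenated bromoalkene. The C4/C5 benzoylation question remains.
- Comparison: this road is shorter and stereochemically safer. The chosen plan sets against it a cheap crystalline starting material that already carries C7, no C–C bond formation, and C1 and C4 made in one operation.

**Alternative 2:** The cut is the C3–C4 ring bond. The acyclic (Z)-iodoalkenyl aldehyde A4 would close to cyclohexenol A5 with catalytic CrCl2 and NiCl2, Me3SiCl, and cathodic regeneration of divalent chromium against an aluminium anode.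
- Merits: all oxygens are differentiated before ring closure, with the C5 benzoate already in place, so no late regioselective acylation is needed. This is a real advantage over the chosen plan, which relies on a catalyst-directed benzoylation at the end.
- Weak points: A4 needs three stereocentres and a trisubstituted (Z)-iodoalkene built in open-chain form. The C4 configuration is uncertain: polar Felkin–Anh control favours the cis C4/C5 relation, whereas the cyclic transition state favours a pseudoequatorial C4 oxygen trans to O5. The α-benzoyloxy aldehyde is prone to epimerisation, and the electrochemical variant has little backing for such ring closures.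
- Comparison: it is longer, and only one centre is set in the key step, with doubtful control.

**Alternative 3:** The cut is C1–C2. The altro-configured methyl 6-deoxyhex-5-enopyranoside A6 would rearrange with Ti(OiPr)Cl3 by endocyclic C–O cleavage and enolate recombination to cyclohexanone A7.
- Merits: C4, C5 and C6 come from the sugar, the C1 methoxy group is the glycosidic one (no methylation step), and the C5 benzoate is in place. On oxygen differentiation it is the most complete of the four.
- Weak points: the altro sugar takes several steps to prepare. A7 is a β-methoxy, β′-benzoyloxy ketone, and the enolisation needed to install C7 and the C2=C3 alkene invites loss of methanol or benzoic acid. Retention at C1 in the rearrangement is not assured with a neighbouring ester.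
- Comparison: the chosen plan is shorter, has C7 and the alkene position fixed from the start, and avoids enolate chemistry.

Key step: step 9

Remark on the chemistry: commercial (−)-shikimic acid is taken as the natural (3R,4S,5R) enantiomer, and acid released in acylations and silylation is counted as the salt of the amine base used.

## Route

Step 1
Reactants: 1 (−)-shikimic acid
Product: 3 methyl 3,4-O-isopropylidene shikimate (shikimate numbering; 5-OH free), via methyl shikimate 2 (not isolated)
Conditions: MeOH, camphor-10-sulfonic acid (cat.), reflux; then Me2C(OMe)2, acetone, rt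
Reagents that add atoms: methanol, CO; 2,2-dimethoxypropane, COC(C)(C)OC
Why: Fischer esterification followed by acid-catalysed transketalisation; only the cis-3,4-diol can form a cis-fused dioxolane, so the trans 5-hydroxyl is left free. No stereocentre is touched.

Step 2
Reactants: 3 methyl 3,4-O-isopropylidene shikimate
Product: 4 methyl 3,4-O-isopropylidene-5-O-pivaloylshikimate
Conditions: t-BuCOCl, pyridine, 4-(dimethylamino)pyridine (cat.), CH2Cl2, 0 °C to rt
Reagents that add atoms: pivaloyl chloride, CC(C)(C)C(=O)Cl
Why: Acylation of the only free hydroxyl. A pivalate is chosen because it resists 1,2-acyl shift to the neighbouring oxygen in steps 3–5, ionises only slowly with palladium, and is later removed by the hydride that reduces the ester.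

Step 3
Reactants: 4 methyl 3,4-O-isopropylidene-5-O-pivaloylshikimate
Product: 5 methyl 5-O-pivaloylshikimate (free cis-3,4-diol)
Conditions: AcOH/H2O (4:1), 50 °C
Reagents that add atoms: none
Why: Acid hydrolysis of the isopropylidene ketal; the methyl ester and the hindered pivalate are stable, and acyl shift is slow in acid.

Step 4
Reactants: 5 methyl 5-O-pivaloylshikimate
Product: 6 methyl 3,4-O-carbonyl-5-O-pivaloylshikimate (cis-fused five-membered cyclic carbonate)
Conditions: 1,1'-carbonyldiimidazole, THF, rt to 50 °C
Reagents that add atoms: 1,1'-carbonyldiimidazole, O=C(n1ccnc1)n1ccnc1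
Why: Carbonylation of a cis-1,2-diol to its cyclic carbonate. This turns the allylic oxygen (target C1) into a leaving group and masks the C6 oxygen in one step.

Step 5
Reactants: 6 methyl 3,4-O-carbonyl-5-O-pivaloylshikimate
Product: 7 methyl (3R,4R)-4-hydroxy-3-(pivaloyloxy)cyclohexa-1,5-diene-1-carboxylate
Conditions: Pd(PPh3)4 (5 mol %), THF, rt to 40 °C
Reagents that add atoms: none
Why: Tsuji–Trost-type decarboxylative elimination: zerovalent palladium ionises the allylic C–O bond with inversion to a π-allyl complex spanning target C1–C3, and the carbonate loses CO2. The alkoxide released on C6, on the face opposite the metal, can remove the C4 hydrogen to give the diene and the free C6 hydroxyl. The C5 and C6 stereocentres are not involved.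

Step 6
Reactants: 7 methyl (3R,4R)-4-hydroxy-3-(pivaloyloxy)cyclohexa-1,5-diene-1-carboxylate
Product: 8 methyl (3R,4R)-4-(tert-butyldimethylsilyloxy)-3-(pivaloyloxy)cyclohexa-1,5-diene-1-carboxylate
Conditions: TBSOTf, 2,6-lutidine, CH2Cl2, −78 to 0 °C
Reagents that add atoms: tert-butyldimethylsilyl trifluoromethanesulfonate, CC(C)(C)[Si](C)(C)OS(=O)(=O)C(F)(F)F
Why: Silylation of the only free hydroxyl under buffered conditions that spare the acid-sensitive diene; the bulky ether later shields the lower face.

Step 7
Reactants: 8 methyl (3R,4R)-4-(tert-butyldimethylsilyloxy)-3-(pivaloyloxy)cyclohexa-1,5-diene-1-carboxylate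
Product: 9 (1R,6R)-6-(tert-butyldimethylsilyloxy)-3-(hydroxymethyl)cyclohexa-2,4-dien-1-ol
Conditions: i-Bu2AlH (6 equiv), CH2Cl2, −78 to −20 °C; aq. potassium sodium tartrate
Reagents that add atoms: none
Why: 1,2-Reduction of the dienoate to the primary allylic alcohol with reductive cleavage of the pivalate in the same operation. The silyl ether survives and the work-up is neutral, so the diene does not aromatise.

Step 8
Reactants: 9 (1R,6R)-6-(tert-butyldimethylsilyloxy)-3-(hydroxymethyl)cyclohexa-2,4-dien-1-ol; 10 benzoyl chloride
Product: 11 [(3R,4R)-4-(tert-butyldimethylsilyloxy)-3-hydroxycyclohexa-1,5-dien-1-yl]methyl benzoate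
Conditions: PhCOCl (1.05 equiv), 2,4,6-collidine, CH2Cl2, −78 to −40 °C
Reagents that add atoms: none
Why: Kinetically selective acylation of the primary allylic hydroxyl over the secondary C5 hydroxyl, which is flanked by the silyl ether. It installs the C7 benzoate of the target and leaves C5–OH as the sole hydrogen-bond donor.

Step 9
Reactants: 11 [(3R,4R)-4-(tert-butyldimethylsilyloxy)-3-hydroxycyclohexa-1,5-dien-1-yl]methyl benzoate; 12 dioxygen
Product: 13 [(1S,4R,5R,6S)-6-(tert-butyldimethylsilyloxy)-5-hydroxy-1,4-epidioxycyclohex-2-en-3-yl]methyl benzoate (target numbering; O–O bridge cis to C5–OH, trans to C6–OSi)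
Conditions: O2, 5,10,15,20-tetraphenylporphyrin C44H30N4 (1 mol %), white LED, CH2Cl2, −20 °C
Reagents that add atoms: none
Why: Energy transfer from the photoexcited porphyrin converts 12 into singlet oxygen, which adds to the ring-locked s-cis diene C1=C2–C3=C4 of 11 in a concerted, suprafacial [4+2] cycloaddition; the closest known reaction type is the dye-sensitised photooxygenation of cyclohexa-1,3-dienes to 2,3-dioxabicyclo[2.2.2]oct-5-enes used for conduritol-type cyclitols. The one ring closed, the six-membered 3,6-dihydro-1,2-dioxine O–O–C1–C2=C3–C4, is formed by cycloaddition with both C–O bonds made in the same step, so the O–O unit bridges one face and C1–O and C4–O emerge cis. The new stereocentres C1 and C4 are therefore set together by the face of approach, which the substrate chooses: the free C5 hydroxyl, allylic to the C4 terminus, hydrogen-bonds to the incoming oxygen and guides it syn, while the silyl ether on the opposite face at C6, allylic to the C1 terminus, blocks the anti approach. Because C5–O and C6–O are trans, both effects point to the same face and should give the (1S,4R) peroxide. The step needs π-facial selectivity and [4+2] rather than Schenck ene reactivity; the first is supported by a non-hydrogen-bonding solvent at low temperature, the second by the cisoid diene and the absence of a free C7 hydroxyl. The peroxide is kept cold and free of amine base to avoid Kornblum–DeLaMare rearrangement.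

Step 10
Reactants: 13 endoperoxide
Product: 14 [(3S,4R,5R,6R)-4-(tert-butyldimethylsilyloxy)-3,5,6-trihydroxycyclohex-1-en-1-yl]methyl benzoate (target numbering: C1, C4, C5 hydroxyls, C6 silyl ether)
Conditions: thiourea, MeOH, 0 °C to rt
Reagents that add atoms: none
Why: Neutral two-electron reduction of the O–O bond by thiourea, the standard way to turn diene endoperoxides into cis-ene-1,4-diols. No C–O bond is broken, so C1 and C4 keep their configuration and the benzoate and silyl ether are untouched.

Step 11
Reactants: 14 triol
Product: 15 the 4,5-O-isopropylidene derivative of 14, (1S,4R,5R,6R) in target numbering, C1–OH free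
Conditions: Me2C(OMe)2, pyridinium p-toluenesulfonate (cat.), CH2Cl2, rt
Reagents that add atoms: 2,2-dimethoxypropane, COC(C)(C)OC
Why: Thermodynamic ketalisation of the only cis-vicinal diol (C4/C5). C1–OH is 1,4 to C4 and its other neighbour is silylated, so it cannot form a cyclic ketal and stays free.

Step 12
Reactants: 15 acetonide with free C1–OH
Product: 16 the C1 methyl ether of 15, (1S,4R,5R,6R) in target numbering
Conditions: Me3OBF4, 1,8-bis(dimethylamino)naphthalene, 4 Å molecular sieves, CH2Cl2, 0 °C to rt
Reagents that add atoms: trimethyloxonium tetrafluoroborate, C[O+](C)C.F[B-](F)(F)F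
Why: O-Methylation of the single free hydroxyl with an oxonium salt and a non-nucleophilic amine. No alkoxide is formed, so the neighbouring silyl group does not migrate and the benzoate is not cleaved; the configuration at C1 is retained.

Step 13
Reactants: 16 methyl ether
Product: 17 [(3S,4S,5R,6R)-4,5,6-trihydroxy-3-methoxycyclohex-1-en-1-yl]methyl benzoate
Conditions: CF3CO2H/H2O (4:1), 0 °C to rt
Reagents that add atoms: none
Why: Aqueous acid hydrolyses the isopropylidene ketal and the secondary silyl ether in one operation. The allylic C–O bonds are deactivated toward ionisation by their oxygenated neighbours, and the primary benzoate is stable to aqueous acid.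

Step 14
Reactants: 17 triol; 10 benzoyl chloride
Product: 18 [(3S,4R,5R,6R)-5-(benzoyloxy)-4,6-dihydroxy-3-methoxycyclohex-1-en-1-yl]methyl benzoate (the target)
Conditions: PhCOCl (1.1 equiv), Ph2BOCH2CH2NH2 (10 mol %), i-Pr2NEt, MeCN, rt
Reagents that add atoms: none
Why: Diarylborinic acid-catalysed regioselective acylation of a cis-1,2-diol: the catalyst binds the cis C4/C5 pair as a tetracoordinate borinate and the equatorial C5 oxygen is acylated. The pseudoaxial allylic C4–OH (next to the substituted C3) and the unbound trans C6–OH should be left, as in the 3-O-acylation of rhamno-type pyranoside triols.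

## Compound list

1 | (−)-shikimic acid, (3R,4S,5R)-3,4,5-trihydroxycyclohex-1-ene-1-carboxylic acid | C1[C@H]([C@@H]([C@@H](C=C1C(=O)O)O)O)O | starting material
2 | methyl shikimate, methyl (3R,4S,5R)-3,4,5-trihydroxycyclohex-1-ene-1-carboxylate | O[C@@H]1C=C(C(=O)OC)C[C@@H](O)[C@@H]1O | intermediate
3 | methyl 3,4-O-isopropylidene shikimate | CC1(C)O[C@@H]2C=C(C(=O)OC)C[C@@H](O)[C@@H]2O1 | intermediate
4 | methyl 3,4-O-isopropylidene-5-O-pivaloylshikimate | CC1(C)O[C@@H]2C=C(C(=O)OC)C[C@@H](OC(=O)C(C)(C)C)[C@@H]2O1 | intermediate
5 | methyl 5-O-pivaloylshikimate | O[C@@H]1C=C(C(=O)OC)C[C@@H](OC(=O)C(C)(C)C)[C@@H]1O | intermediate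
6 | methyl 3,4-O-carbonyl-5-O-pivaloylshikimate | O=C1O[C@@H]2C=C(C(=O)OC)C[C@@H](OC(=O)C(C)(C)C)[C@@H]2O1 | intermediate
7 | methyl (3R,4R)-4-hydroxy-3-(pivaloyloxy)cyclohexa-1,5-diene-1-carboxylate | C1=CC(C(=O)OC)=C[C@@H](OC(=O)C(C)(C)C)[C@@H]1O | intermediate
8 | methyl (3R,4R)-4-(tert-butyldimethylsilyloxy)-3-(pivaloyloxy)cyclohexa-1,5-diene-1-carboxylate | C1=CC(C(=O)OC)=C[C@@H](OC(=O)C(C)(C)C)[C@@H]1O[Si](C)(C)C(C)(C)C | intermediate
9 | (1R,6R)-6-(tert-butyldimethylsilyloxy)-3-(hydroxymethyl)cyclohexa-2,4-dien-1-ol | C1=CC(CO)=C[C@@H](O)[C@@H]1O[Si](C)(C)C(C)(C)C | intermediate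
10 | benzoyl chloride | O=C(Cl)c1ccccc1 | starting material
11 | [(3R,4R)-4-(tert-butyldimethylsilyloxy)-3-hydroxycyclohexa-1,5-dien-1-yl]methyl benzoate | C1=CC(COC(=O)c2ccccc2)=C[C@@H](O)[C@@H]1O[Si](C)(C)C(C)(C)C | intermediate
12 | dioxygen | O=O | starting material
13 | [(1S,4R,5R,6S)-6-(tert-butyldimethylsilyloxy)-5-hydroxy-1,4-epidioxycyclohex-2-en-3-yl]methyl benzoate (target numbering) | O1O[C@H]2C=C(COC(=O)c3ccccc3)[C@@H]1[C@@H](O)[C@@H]2O[Si](C)(C)C(C)(C)C | intermediate
14 | [(3S,4R,5R,6R)-4-(tert-butyldimethylsilyloxy)-3,5,6-trihydroxycyclohex-1-en-1-yl]methyl benzoate | O[C@H]1C=C(COC(=O)c2ccccc2)[C@@H](O)[C@@H](O)[C@@H]1O[Si](C)(C)C(C)(C)C | intermediate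
15 | 4,5-O-isopropylidene derivative of 14 (C1–OH free) | O[C@H]1C=C(COC(=O)c2ccccc2)[C@@H](OC3(C)C)[C@@H](O3)[C@@H]1O[Si](C)(C)C(C)(C)C | intermediate
16 | C1 methyl ether of 15 | CO[C@H]1C=C(COC(=O)c2ccccc2)[C@@H](OC3(C)C)[C@@H](O3)[C@@H]1O[Si](C)(C)C(C)(C)C | intermediate
17 | [(3S,4S,5R,6R)-4,5,6-trihydroxy-3-methoxycyclohex-1-en-1-yl]methyl benzoate | CO[C@H]1C=C(COC(=O)c2ccccc2)[C@@H](O)[C@@H](O)[C@@H]1O | intermediate
18 | [(3S,4R,5R,6R)-5-(benzoyloxy)-4,6-dihydroxy-3-methoxycyclohex-1-en-1-yl]methyl benzoate | CO[C@H]1C=C(COC(=O)c2ccccc2)[C@@H](O)[C@@H](OC(=O)c2ccccc2)[C@@H]1O | target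

## Step count and least certain steps

Total: 14 steps. Longest linear sequence: 14 steps from 1; 10 and 12 enter at steps 8, 9 and 14.

**Step 9 (key step).** The likely failure is erosion of π-facial selectivity. If the diene sits in the conformer with C5–OH and C6–OSi pseudoequatorial, the hydroxyl lies near the diene plane, and hydrogen bonding to the silyl ether oxygen or the C7 benzoate carbonyl competes with guidance of the oxygen. Ene oxidation and base-triggered rearrangement of the peroxide are secondary risks. Fallback, setting out from 11: epoxidation of the C3=C4 bond directed syn by the allylic C5 hydroxyl (VO(acac)2, t-BuOOH, CH2Cl2) would give the 3,4-epoxide F1. Pd(PPh3)4 with levulinic acid would ionise its allylic C3–O bond with inversion and deliver the carboxylate anti to the metal at the less substituted terminus C1, cis-1,4 to the C4 oxygen, giving the C1 levulinate F2. Hydrazine acetate would remove the levulinate beside the benzoate and return the route at 14.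

**Step 5.** The π-allylpalladium intermediate may decay by hydride migration from the carbinol carbon (the C6 hydrogen is syn to the metal), leading to a ketone and then a phenol. The allylic pivalate of the product may also ionise and aromatise, and the transient alkoxide may trigger acyl shift. Fallback, setting out from 5: SOCl2/Et3N would give the cyclic sulfite F3. Lithium bromide would open it at the allylic carbon with inversion, and sulfur dioxide would be lost on work-up to give the trans-bromohydrin F4. Silylation (TBSOTf, 2,6-lutidine) would give the bromo silyl ether F5, and DBU would effect 1,4-dehydrobromination, rejoining the route at 8.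

**Step 14.** The likely failure is loss of site selectivity among three secondary hydroxyls: acylation at the unhindered C6–OH or the allylic C4–OH, double acylation, or benzoyl shift from O5 under the amine base. Fallback, setting out from 16: AcOH/H2O at 40 °C would hydrolyse only the ketal and give the C6-silylated 4,5-diol F6. With C6 still capped, the same borinate-directed benzoylation would have only the cis pair to choose from and would give the C5 benzoate F7. HF·pyridine in THF, which is not basic enough to move the ester, would then release 18.

**Step 13.** Strong aqueous acid may ionise the allylic C1–OMe or C4–O bonds, shift the C7 benzoate to O4, or leave the hindered silyl ether partly in place. Fallback, setting out from 16: Bu4NF buffered with AcOH would remove the silyl group first to give the C6 alcohol F8, and mild aqueous acetic acid would then cleave the ketal, returning at 17.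

## Further compounds

F1 | step 9 | 3,4-epoxide of 11, oxirane cis to C5–OH | C1=C[C@@]2(COC(=O)c3ccccc3)O[C@H]2[C@@H](O)[C@@H]1O[Si](C)(C)C(C)(C)C
F2 | step 9 | C1 levulinate of 14 | CC(=O)CCC(=O)O[C@H]1C=C(COC(=O)c2ccccc2)[C@@H](O)[C@@H](O)[C@@H]1O[Si](C)(C)C(C)(C)C
F3 | step 5 | methyl 5-O-pivaloylshikimate 3,4-cyclic sulfite | O=S1O[C@@H]2C=C(C(=O)OC)C[C@@H](OC(=O)C(C)(C)C)[C@@H]2O1
F4 | step 5 | methyl 3-bromo-3-deoxy-5-O-pivaloyl-3-epi-shikimate (trans-bromohydrin) | Br[C@H]1C=C(C(=O)OC)C[C@@H](OC(=O)C(C)(C)C)[C@@H]1O
F5 | step 5 | 4-O-tert-butyldimethylsilyl ether of F4 | Br[C@H]1C=C(C(=O)OC)C[C@@H](OC(=O)C(C)(C)C)[C@@H]1O[Si](C)(C)C(C)(C)C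
F6 | step 14 | C6-silylated 4,5-diol (16 without the acetonide) | CO[C@H]1C=C(COC(=O)c2ccccc2)[C@@H](O)[C@@H](O)[C@@H]1O[Si](C)(C)C(C)(C)C
F7 | step 14 | C6 tert-butyldimethylsilyl ether of 18 | CO[C@H]1C=C(COC(=O)c2ccccc2)[C@@H](O)[C@@H](OC(=O)c2ccccc2)[C@@H]1O[Si](C)(C)C(C)(C)C
F8 | step 13 | C6 alcohol (16 without the silyl group) | CO[C@H]1C=C(COC(=O)c2ccccc2)[C@@H](OC3(C)C)[C@@H](O3)[C@@H]1O
A1 | alternative 1 | (1S,2S)-3-bromocyclohexa-3,5-diene-1,2-diol | BrC1=CC=C[C@H](O)[C@@H]1O
A2 | alternative 1 | acetonide of A1 | BrC1=CC=C[C@@H]2OC(C)(C)O[C@H]12
A3 | alternative 1 | C1,C6 epoxide of A2, anti to the acetonide | BrC1=C[C@H]2O[C@H]2[C@@H]2OC(C)(C)O[C@H]12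
A4 | alternative 2 | acyclic (Z)-iodoalkenyl aldehyde (C4 aldehyde, C5 benzoate, C6 4-methoxybenzyl ether, C1 methyl ether, C7 silyl ether) | O=C[C@@H](OC(=O)c1ccccc1)[C@H](OCc1ccc(OC)cc1)[C@@H](OC)/C=C(\I)CO[Si](C)(C)C(C)(C)C
A5 | alternative 2 | cyclohexenol with free C4–OH, C5 benzoate, C6 4-methoxybenzyl ether, C7 silyl ether | CO[C@H]1C=C(CO[Si](C)(C)C(C)(C)C)[C@@H](O)[C@@H](OC(=O)c2ccccc2)[C@@H]1OCc1ccc(OC)cc1
A6 | alternative 3 | altro-configured methyl 6-deoxyhex-5-enopyranoside (2-O-naphthylmethyl, 3-O-benzoyl, 4-O-silyl) | C=C1O[C@H](OC)[C@@H](OCc2ccc3ccccc3c2)[C@H](OC(=O)c2ccccc2)[C@@H]1O[Si](C)(C)C(C)(C)C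
A7 | alternative 3 | cyclohexanone with C3 ketone, C1 methoxy, C6 naphthylmethyl ether, C5 benzoate, C4 silyl ether | O=C1C[C@H](OC)[C@@H](OCc2ccc3ccccc3c2)[C@H](OC(=O)c2ccccc2)[C@@H]1O[Si](C)(C)C(C)(C)C
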